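**Retrosynthetic overview**
1. Target ⇐ one Lindlar semihydrogenation of a bis-alkyne ⇐ Negishi coupling joining oxazole C4 to the terminal CH2 (C5') of the pent-2-ynoate arm: a primary alkylzinc iodide carried by the intact macrolactone plus methyl [3-(4-bromo-oxazol-2-yl)prop-2-ynyl]carbamate.
2. Enabling feature: oxazole C4 (between N3 and the unsubstituted C5–H) carries only that CH2, so it can be a plain C–Br electrophile; the CH2 is primary; and both Z-olefins (C2'=C3' next to the ester C=O, and the propenyl C=C on oxazole C2) are 1,2-disubstituted, so both can be stored as alkynes that tolerate RZnI and palladium and are released together.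
3. Alkyl iodide ⇐ Mitsunobu inversion at C5 of the all-equatorial macrolactone alcohol with 5-iodopent-2-ynoic acid; bromo-oxazole ⇐ 4-bromooxazole (C2 zincation/iodination, then Sonogashira).
4. Macrolactone alcohol ⇐ Prins macrocyclisation of an acetal ester/homoallylic alcohol; open chain from 3-methylglutarate (C7–C11, C9 by esterase desymmetrisation), (R)-2-propyloxirane (C12–C16, C13), Evans–Tishchenko reduction (C11 plus the C1–C3 ester) and allylboration (C4–C6, C7).
5. Ring order: oxazole bought intact; a 1,3-dithiane is a temporary ring (steps 4 to 7); oxane ring and 14-membered lactone close together in step 14.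

Key step: step 20

Assumption: the SMILES is taken literally, i.e. (3R,5R,7R,9S,11R,13R) in macrolide numbering (C1 = lactone carbonyl, C16 = propyl terminus), and 4-bromo-1,3-oxazole, 4-iodobut-1-yne and (R)-2-propyloxirane are taken as catalogue chemicals.

**Step 1**
Reactants: 1 dimethyl 3-methylpentanedioate
Product: 2 (3R)-5-methoxy-3-methyl-5-oxopentanoic acid
Conditions: pig liver esterase, NaH2PO4/Na2HPO4 buffer pH 7, NaOH (pH-stat), 25 °C; HCl to pH 2
Reagents that add atoms: water, O
Why: Enzymatic desymmetrisation: the esterase hydrolyses one of the two enantiotopic ester groups of the prochiral diester, which should fix C9 of the target in the (R)-half-ester.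

**Step 2**
Reactants: 2 (3R)-5-methoxy-3-methyl-5-oxopentanoic acid
Product: 4 (4R)-4-methyloxan-2-one, via hydroxy ester 3 (not isolated)
Conditions: BH3·SMe2, THF, 0 °C to rt; MeOH; then TsOH (cat.), toluene, rt
Reagents that add atoms: none
Why: Chemoselective borane reduction of the free acid beside the methyl ester, then acid-catalysed lactonisation; no stereocentre is touched, the acid carbon becomes C7 and the ester carbon C11.

**Step 3**
Reactants: 4 (4R)-4-methyloxan-2-one
Product: 5 (4R)-4-methyloxan-2-ol (anomer mixture)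
Conditions: i-Bu2AlH, CH2Cl2, −78 °C
Reagents that add atoms: none
Why: Low-temperature half-reduction of a δ-lactone stops at the lactol because the aluminium hemiacetal does not collapse at −78 °C.

**Step 4**
Reactants: 5 (4R)-4-methyloxan-2-ol
Product: 6 (3R)-4-(1,3-dithian-2-yl)-3-methylbutan-1-ol
Conditions: HS(CH2)3SH, BF3·OEt2, CH2Cl2, −20 to 0 °C
Reagents that add atoms: propane-1,3-dithiol, SCCCS
Why: Lewis acid-mediated thioacetalisation of the open hydroxy aldehyde turns C11 into a 1,3-dithiane (Corey–Seebach acyl anion precursor) and frees the C7 hydroxyl.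

**Step 5**
Reactants: 6 (3R)-4-(1,3-dithian-2-yl)-3-methylbutan-1-ol
Product: 7 tert-butyl{[(3R)-4-(1,3-dithian-2-yl)-3-methylbutyl]oxy}dimethylsilane
Conditions: TBSCl, imidazole, CH2Cl2, rt
Reagents that add atoms: tert-butyl(chloro)dimethylsilane, CC(C)(C)[Si](C)(C)Cl
Why: Standard silylation of the primary alcohol so that C7 survives the strongly basic step that follows.

**Step 6**
Reactants: 7 tert-butyl{[(3R)-4-(1,3-dithian-2-yl)-3-methylbutyl]oxy}dimethylsilane; 8 (2R)-2-propyloxirane
Product: 9 (2R)-1-{2-[(2R)-4-{[tert-butyl(dimethyl)silyl]oxy}-2-methylbutyl]-1,3-dithian-2-yl}pentan-2-ol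
Conditions: t-BuLi, THF/HMPA (10:1), −78 °C; then 8, −78 to −20 °C; H2O
Reagents that add atoms: none
Why: Corey–Seebach alkylation: the 2-lithio-1,3-dithiane opens the terminal epoxide at its CH2 carbon by SN2, so C13 keeps the (R)-configuration bought with 8.

**Step 7**
Reactants: 9 (2R)-1-{2-[(2R)-4-{[tert-butyl(dimethyl)silyl]oxy}-2-methylbutyl]-1,3-dithian-2-yl}pentan-2-ol
Product: 10 (3R,7R)-1-{[tert-butyl(dimethyl)silyl]oxy}-7-hydroxy-3-methyldecan-5-one
Conditions: MeI, CaCO3, MeCN/H2O (9:1), 45 °C
Reagents that add atoms: water, O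
Why: S-Methylation turns the dithiane sulfur atoms into leaving groups and buffered hydrolysis releases the C11 ketone without dehydrating the β-hydroxy ketone or cleaving the silyl ether.

**Step 8**
Reactants: 11 methyl 3,3-dimethoxypropanoate
Product: 12 3,3-dimethoxypropanal
Conditions: i-Bu2AlH, CH2Cl2, −78 °C; used freshly distilled
Reagents that add atoms: none
Why: Half-reduction of the methyl ester at −78 °C gives the aldehyde that serves as hydride donor and acyl source in step 9.

**Step 9**
Reactants: 10 (3R,7R)-1-{[tert-butyl(dimethyl)silyl]oxy}-7-hydroxy-3-methyldecan-5-one; 12 3,3-dimethoxypropanal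
Product: 13 (4R,6R,8R)-10-{[tert-butyl(dimethyl)silyl]oxy}-6-hydroxy-8-methyldecan-4-yl 3,3-dimethoxypropanoate
Conditions: SmI2 (0.3 equiv), 12 (5 equiv), THF, −10 °C
Reagents that add atoms: none
Why: Evans–Tishchenko reduction: the hemiacetal of the C13 hydroxyl with 12 is bound to trivalent samarium together with the ketone and delivers hydride intramolecularly through a chair-like bicyclic transition state, which should set C11 as (R), 1,3-anti to C13, and leave C13 acylated with the complete C1–C3 unit.

**Step 10**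
Reactants: 13 (4R,6R,8R)-10-{[tert-butyl(dimethyl)silyl]oxy}-6-hydroxy-8-methyldecan-4-yl 3,3-dimethoxypropanoate
Product: 14 (4R,6R,8R)-10-{[tert-butyl(dimethyl)silyl]oxy}-6-methoxy-8-methyldecan-4-yl 3,3-dimethoxypropanoate
Conditions: MeOTf, 2,6-di-tert-butyl-4-methylpyridine, CH2Cl2, 0 °C to rt
Reagents that add atoms: methyl trifluoromethanesulfonate, COS(=O)(=O)C(F)(F)F
Why: Non-basic O-methylation (methyl triflate with a hindered pyridine) etherifies the C11 hydroxyl without 1,3-acyl migration or β-elimination of the acetal ester.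

**Step 11**
Reactants: 14 (4R,6R,8R)-10-{[tert-butyl(dimethyl)silyl]oxy}-6-methoxy-8-methyldecan-4-yl 3,3-dimethoxypropanoate
Product: 15 (4R,6R,8R)-10-hydroxy-6-methoxy-8-methyldecan-4-yl 3,3-dimethoxypropanoate
Conditions: Bu4NF, AcOH, THF, 0 °C to rt
Reagents that add atoms: none
Why: Buffered fluoride cleaves the primary silyl ether while the ester, the acetal and the methyl ether are untouched.

**Step 12**
Reactants: 15 (4R,6R,8R)-10-hydroxy-6-methoxy-8-methyldecan-4-yl 3,3-dimethoxypropanoate
Product: 16 (4R,6R,8S)-6-methoxy-8-methyl-10-oxodecan-4-yl 3,3-dimethoxypropanoate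
Conditions: Dess–Martin periodinane, NaHCO3, CH2Cl2, 0 °C to rt
Reagents that add atoms: none
Why: Dess–Martin oxidation under buffered conditions gives the C7 aldehyde, which has no epimerisable α-centre, and leaves the acetal alone.

**Step 13**
Reactants: 16 (4R,6R,8S)-6-methoxy-8-methyl-10-oxodecan-4-yl 3,3-dimethoxypropanoate
Product: 17 (4R,6R,8R,10S)-10-hydroxy-6-methoxy-8-methyltridec-12-en-4-yl 3,3-dimethoxypropanoate
Conditions: (−)-Ipc2BOMe, CH2=CHCH2MgBr, Et2O, 0 °C to rt; then 16, −78 °C; HOCH2CH2NH2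
Reagents that add atoms: allylmagnesium bromide, C=CC[Mg]Br (allyl group, relayed through boron)
Why: Brown allylboration under reagent control: the allylborane derived from (+)-α-pinene should add to the Si face of the aldehyde through a chair Zimmerman–Traxler transition state, setting C7 (10S in 17), and it does not attack esters at −78 °C.

**Step 14**
Reactants: 17 (4R,6R,8R,10S)-10-hydroxy-6-methoxy-8-methyltridec-12-en-4-yl 3,3-dimethoxypropanoate
Product: 19 (1R,5R,7R,9S,11R,13S)-13-hydroxy-7-methoxy-9-methyl-5-propyl-4,15-dioxabicyclo[9.3.1]pentadecan-3-one, via macrolactone trifluoroacetate 18 (not isolated)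
Conditions: CF3CO2H (20 equiv), CH2Cl2 (2 mM), 0 °C to rt; then K2CO3, MeOH, 0 °C
Reagents that add atoms: trifluoroacetic acid, OC(=O)C(F)(F)F (the C5 oxygen)
Why: Prins macrocyclisation: acid ionises the acetal, the C7 hydroxyl captures C3 to give a cyclic oxocarbenium ion and the terminal olefin attacks it in a chair transition state with both ring substituents equatorial, so oxane and 14-membered lactone form together with C3 (R) 2,6-cis to C7 and trifluoroacetate entering equatorially at C5 (5S); mild methanolysis then removes only the trifluoroacetyl group.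

**Step 15**
Reactants: 20 4-iodobut-1-yne
Product: 21 5-iodopent-2-ynoic acid
Conditions: LiN(i-Pr)2, THF, −78 °C; CO2; HCl (aq)
Reagents that add atoms: carbon dioxide, O=C=O
Why: Deprotonation of the terminal alkyne, far faster at −78 °C than elimination of the primary iodide, and carboxylation of the lithium acetylide.

**Step 16**
Reactants: 19 (1R,5R,7R,9S,11R,13S)-13-hydroxy-7-methoxy-9-methyl-5-propyl-4,15-dioxabicyclo[9.3.1]pentadecan-3-one; 21 5-iodopent-2-ynoic acid
Product: 22 (1R,5R,7R,9S,11R,13R)-7-methoxy-9-methyl-3-oxo-5-propyl-4,15-dioxabicyclo[9.3.1]pentadecan-13-yl 5-iodopent-2-ynoate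
Conditions: PPh3, DIAD, toluene, 0 °C to rt
Reagents that add atoms: none
Why: Mitsunobu esterification: the acidic ynoic acid displaces the alkoxyphosphonium ion by SN2, inverting C5 from the equatorial (5S) alcohol to the axial (5R) ester of the target.

**Step 17**
Reactants: 23 prop-2-yn-1-amine
Product: 24 methyl prop-2-yn-1-ylcarbamate
Conditions: ClCO2Me, Et3N, CH2Cl2, 0 °C
Reagents that add atoms: methyl chloroformate, COC(=O)Cl
Why: N-Acylation of the primary amine by the chloroformate gives the methyl carbamate of the target.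

**Step 18**
Reactants: 25 4-bromo-1,3-oxazole
Product: 27 4-bromo-2-iodo-1,3-oxazole, via oxazol-2-ylzinc chloride 26 (not isolated)
Conditions: TMPZnCl·LiCl, THF, 25 °C; then I2, 0 °C
Reagents that add atoms: iodine, II
Why: Directed zincation: the hindered zinc amide removes the most acidic ring proton (C2–H between O and N) without ring opening or halogen migration, and iodinolysis of the carbon–zinc bond gives the 2-iodide.

**Step 19**
Reactants: 27 4-bromo-2-iodo-1,3-oxazole; 24 methyl prop-2-yn-1-ylcarbamate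
Product: 28 methyl [3-(4-bromo-1,3-oxazol-2-yl)prop-2-yn-1-yl]carbamate
Conditions: PdCl2(PPh3)2 (3 mol %), CuI (5 mol %), Et3N, THF, rt
Reagents that add atoms: none
Why: Sonogashira coupling at the C2–iodine bond, which undergoes oxidative addition far faster than the C4–bromine bond, so the bromide is kept for the key step.

**Step 20**
Reactants: 22 (1R,5R,7R,9S,11R,13R)-7-methoxy-9-methyl-3-oxo-5-propyl-4,15-dioxabicyclo[9.3.1]pentadecan-13-yl 5-iodopent-2-ynoate; 28 methyl [3-(4-bromo-1,3-oxazol-2-yl)prop-2-yn-1-yl]carbamate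
Product: 30 (1R,5R,7R,9S,11R,13R)-7-methoxy-9-methyl-3-oxo-5-propyl-4,15-dioxabicyclo[9.3.1]pentadecan-13-yl 5-[2-(3-{[methoxycarbonyl]amino}prop-1-yn-1-yl)-1,3-oxazol-4-yl]pent-2-ynoate, via alkylzinc iodide 29 (not isolated)
Conditions: Zn dust (activated), LiCl, THF, 30 °C; then slow addition to 28, Pd(OAc)2 (4 mol %), SPhos (8 mol %), THF, 25 °C
Reagents that add atoms: none
Why: Zinc metal inserts into the primary carbon–iodine bond of 22 to give alkylzinc iodide 29; zerovalent palladium, formed in situ from Pd(OAc)2 and SPhos, adds oxidatively to the C4–Br bond of 28, transmetalation transfers the CH2 group and reductive elimination forges the C(sp3)–C4 bond (Negishi coupling; closest known type: primary alkylzinc halides with five-membered heteroaryl bromides, including partners with free N–H groups). No ring is closed and no stereocentre is created; the six stereocentres of the macrolactone are remote from the reacting carbon and the medium is neutral, so none should be scrambled. The selectivity needed is chemoselectivity: the reagent must ignore the lactone, the ynoate, the carbamate and its N–H, which the low basicity and nucleophilicity of RZnI should secure, and C4–Br is the only carbon–halogen bond offered to palladium. β-Hydride elimination from the alkylpalladium intermediate should be outrun by reductive elimination at the bulky, electron-rich biarylphosphine. Both future Z-olefins are present as alkynes, which cannot undergo Z/E isomerisation under zinc or palladium. The step thus delivers in one flask the full carbon skeleton and every heteroatom of the target from two protecting-group-free halves.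

**Step 21**
Reactants: 30 (1R,5R,7R,9S,11R,13R)-7-methoxy-9-methyl-3-oxo-5-propyl-4,15-dioxabicyclo[9.3.1]pentadecan-13-yl 5-[2-(3-{[methoxycarbonyl]amino}prop-1-yn-1-yl)-1,3-oxazol-4-yl]pent-2-ynoate
Product: 31 target
Conditions: H2 (1 atm), Pd/CaCO3 poisoned with Pb(OAc)2 (Lindlar catalyst), quinoline, EtOAc, rt
Reagents that add atoms: none
Why: Lindlar semihydrogenation adds H2 syn to both disubstituted alkynes on the poisoned palladium surface, which should give the (2Z)-enoate and the (Z)-alkenyl oxazole in one operation without touching the oxazole or the esters.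

**Compound list**
1 | dimethyl 3-methylpentanedioate | COC(=O)CC(C)CC(=O)OC | starting material
2 | (3R)-5-methoxy-3-methyl-5-oxopentanoic acid | COC(=O)C[C@H](C)CC(=O)O | intermediate
3 | methyl (3R)-5-hydroxy-3-methylpentanoate | COC(=O)C[C@H](C)CCO | intermediate
4 | (4R)-4-methyloxan-2-one | O=C1C[C@H](C)CCO1 | intermediate
5 | (4R)-4-methyloxan-2-ol (anomer mixture) | OC1C[C@H](C)CCO1 | intermediate
6 | (3R)-4-(1,3-dithian-2-yl)-3-methylbutan-1-ol | S1CCCSC1C[C@H](C)CCO | intermediate
7 | tert-butyl{[(3R)-4-(1,3-dithian-2-yl)-3-methylbutyl]oxy}dimethylsilane | S1CCCSC1C[C@H](C)CCO[Si](C)(C)C(C)(C)C | intermediate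
8 | (2R)-2-propyloxirane | CCC[C@@H]1CO1 | starting material
9 | (2R)-1-{2-[(2R)-4-{[tert-butyl(dimethyl)silyl]oxy}-2-methylbutyl]-1,3-dithian-2-yl}pentan-2-ol | CCC[C@@H](O)CC1(C[C@H](C)CCO[Si](C)(C)C(C)(C)C)SCCCS1 | intermediate
10 | (3R,7R)-1-{[tert-butyl(dimethyl)silyl]oxy}-7-hydroxy-3-methyldecan-5-one | CCC[C@@H](O)CC(=O)C[C@H](C)CCO[Si](C)(C)C(C)(C)C | intermediate
11 | methyl 3,3-dimethoxypropanoate | COC(OC)CC(=O)OC | starting material
12 | 3,3-dimethoxypropanal | COC(OC)CC=O | intermediate
13 | (4R,6R,8R)-10-{[tert-butyl(dimethyl)silyl]oxy}-6-hydroxy-8-methyldecan-4-yl 3,3-dimethoxypropanoate | CCC[C@@H](OC(=O)CC(OC)OC)C[C@H](O)C[C@H](C)CCO[Si](C)(C)C(C)(C)C | intermediate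
14 | (4R,6R,8R)-10-{[tert-butyl(dimethyl)silyl]oxy}-6-methoxy-8-methyldecan-4-yl 3,3-dimethoxypropanoate | CCC[C@@H](OC(=O)CC(OC)OC)C[C@H](OC)C[C@H](C)CCO[Si](C)(C)C(C)(C)C | intermediate
15 | (4R,6R,8R)-10-hydroxy-6-methoxy-8-methyldecan-4-yl 3,3-dimethoxypropanoate | CCC[C@@H](OC(=O)CC(OC)OC)C[C@H](OC)C[C@H](C)CCO | intermediate
16 | (4R,6R,8S)-6-methoxy-8-methyl-10-oxodecan-4-yl 3,3-dimethoxypropanoate | CCC[C@@H](OC(=O)CC(OC)OC)C[C@H](OC)C[C@H](C)CC=O | intermediate
17 | (4R,6R,8R,10S)-10-hydroxy-6-methoxy-8-methyltridec-12-en-4-yl 3,3-dimethoxypropanoate | CCC[C@@H](OC(=O)CC(OC)OC)C[C@H](OC)C[C@H](C)C[C@@H](O)CC=C | intermediate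
18 | (1R,5R,7R,9S,11R,13S)-7-methoxy-9-methyl-3-oxo-5-propyl-4,15-dioxabicyclo[9.3.1]pentadecan-13-yl trifluoroacetate | CCC[C@@H]1C[C@H](OC)C[C@H](C)C[C@@H]2C[C@H](OC(=O)C(F)(F)F)C[C@H](CC(=O)O1)O2 | intermediate
19 | (1R,5R,7R,9S,11R,13S)-13-hydroxy-7-methoxy-9-methyl-5-propyl-4,15-dioxabicyclo[9.3.1]pentadecan-3-one (macrolactone, equatorial 5-OH) | CCC[C@@H]1C[C@H](OC)C[C@H](C)C[C@@H]2C[C@H](O)C[C@H](CC(=O)O1)O2 | intermediate
20 | 4-iodobut-1-yne | C#CCCI | starting material
21 | 5-iodopent-2-ynoic acid | OC(=O)C#CCCI | intermediate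
22 | (1R,5R,7R,9S,11R,13R)-7-methoxy-9-methyl-3-oxo-5-propyl-4,15-dioxabicyclo[9.3.1]pentadecan-13-yl 5-iodopent-2-ynoate | CCC[C@@H]1C[C@H](OC)C[C@H](C)C[C@@H]2C[C@@H](OC(=O)C#CCCI)C[C@H](CC(=O)O1)O2 | intermediate
23 | prop-2-yn-1-amine | C#CCN | starting material
24 | methyl prop-2-yn-1-ylcarbamate | COC(=O)NCC#C | intermediate
25 | 4-bromo-1,3-oxazole | Brc1cocn1 | starting material
26 | (4-bromo-1,3-oxazol-2-yl)zinc chloride (LiCl complex) | Cl[Zn]c1nc(Br)co1 | intermediate
27 | 4-bromo-2-iodo-1,3-oxazole | Ic1nc(Br)co1 | intermediate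
28 | methyl [3-(4-bromo-1,3-oxazol-2-yl)prop-2-yn-1-yl]carbamate | COC(=O)NCC#Cc1nc(Br)co1 | intermediate
29 | (5-{[(1R,5R,7R,9S,11R,13R)-7-methoxy-9-methyl-3-oxo-5-propyl-4,15-dioxabicyclo[9.3.1]pentadecan-13-yl]oxy}-5-oxopent-3-yn-1-yl)zinc iodide | CCC[C@@H]1C[C@H](OC)C[C@H](C)C[C@@H]2C[C@@H](OC(=O)C#CCC[Zn]I)C[C@H](CC(=O)O1)O2 | intermediate
30 | (1R,5R,7R,9S,11R,13R)-7-methoxy-9-methyl-3-oxo-5-propyl-4,15-dioxabicyclo[9.3.1]pentadecan-13-yl 5-[2-(3-{[methoxycarbonyl]amino}prop-1-yn-1-yl)-1,3-oxazol-4-yl]pent-2-ynoate | CCC[C@@H]1C[C@H](OC)C[C@H](C)C[C@@H]2C[C@@H](OC(=O)C#CCCc3coc(C#CCNC(=O)OC)n3)C[C@H](CC(=O)O1)O2 | intermediate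
31 | (1R,5R,7R,9S,11R,13R)-7-methoxy-9-methyl-3-oxo-5-propyl-4,15-dioxabicyclo[9.3.1]pentadecan-13-yl (2Z)-5-{2-[(1Z)-3-{[methoxycarbonyl]amino}prop-1-en-1-yl]-1,3-oxazol-4-yl}pent-2-enoate | CCC[C@@H]1C[C@H](OC)C[C@H](C)C[C@@H]2C[C@@H](OC(=O)/C=C\CCc3coc(/C=C\CNC(=O)OC)n3)C[C@H](CC(=O)O1)O2 | target

**Step count and risks**
Total step count: 21. Longest linear sequence: 16 steps (1 to 7, 9 to 14, 16, 20, 21).

Steps most likely to fail:

1. Step 20. The alkylzinc reagent may be protonated by the carbamate N–H, or the alkylpalladium intermediate may undergo β-hydride elimination, so that the advanced macrolactone fragment is consumed without coupling. Fallback: the carbon–carbon bond would be made on small partners that can be used in excess, and the halves joined through the ester instead. Setting out from 20, deprotonation with LiN(i-Pr)2 and trapping with ClCO2Me should give methyl 5-iodopent-2-ynoate F1. Zinc insertion (Zn, LiCl, THF) gives (5-methoxy-5-oxopent-3-yn-1-yl)zinc iodide F2, which is coupled in excess with 28 under Pd(OAc)2/SPhos to methyl 5-[2-(3-{[methoxycarbonyl]amino}prop-1-yn-1-yl)-1,3-oxazol-4-yl]pent-2-ynoate F3. LiOH (THF/H2O, 0 °C) should hydrolyse the ynoate ester selectively to 5-[2-(3-{[methoxycarbonyl]amino}prop-1-yn-1-yl)-1,3-oxazol-4-yl]pent-2-ynoic acid F4, and Mitsunobu esterification of 19 with F4 (PPh3, DIAD) comes back to the route at 30.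

2. Step 14. Intermolecular acetal exchange may outrun ring closure and give oligomers, or 2-oxonia-Cope rearrangement may erode C7 before the carbon–carbon bond forms. Fallback: the two ring closures would be separated. Setting out from 17, pyridinium tosylate (cat.) in toluene at 80 °C under high dilution with removal of MeOH should close the 12-membered ring by transacetalisation and elimination under thermodynamic control, giving (3E,6S,8S,10R,12R)-10-methoxy-8-methyl-6-(prop-2-en-1-yl)-12-propyl-1,5-dioxacyclododec-3-en-2-one F5. CF3CO2H (or Me3SiOTf) in CH2Cl2 would then protonate this vinylogous carbonate at C2, generate the oxocarbenium ion inside the ring and trigger a transannular Prins cyclisation, coming back to the route at 18 (then K2CO3/MeOH to 19).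

3. Step 9. Aldehyde 12 may eliminate methanol to 3-methoxyacrolein faster than it enters the samarium-bound hemiacetal, so that reduction and acyl transfer stall. Fallback: a simple acyl group would be transferred first and the C1–C3 unit attached by esterification. Setting out from 10, Evans–Tishchenko reduction with acetaldehyde (SmI2 cat., THF, −10 °C) should give (4R,6R,8R)-10-{[tert-butyl(dimethyl)silyl]oxy}-6-hydroxy-8-methyldecan-4-yl acetate F6. Methylation as in step 10 gives (4R,6R,8R)-10-{[tert-butyl(dimethyl)silyl]oxy}-6-methoxy-8-methyldecan-4-yl acetate F7, and K2CO3/MeOH liberates (4R,6R,8R)-10-{[tert-butyl(dimethyl)silyl]oxy}-6-methoxy-8-methyldecan-4-ol F8. Steglich esterification (DCC, DMAP) of F8 with 3,3-dimethoxypropanoic acid F9, obtained from 11 with LiOH, comes back to the route at 14.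

**Further compounds**
F1 | step 20 | methyl 5-iodopent-2-ynoate | COC(=O)C#CCCI
F2 | step 20 | (5-methoxy-5-oxopent-3-yn-1-yl)zinc iodide | COC(=O)C#CCC[Zn]I
F3 | step 20 | methyl 5-[2-(3-{[methoxycarbonyl]amino}prop-1-yn-1-yl)-1,3-oxazol-4-yl]pent-2-ynoate | COC(=O)C#CCCc1coc(C#CCNC(=O)OC)n1
F4 | step 20 | 5-[2-(3-{[methoxycarbonyl]amino}prop-1-yn-1-yl)-1,3-oxazol-4-yl]pent-2-ynoic acid | OC(=O)C#CCCc1coc(C#CCNC(=O)OC)n1
F5 | step 14 | (3E,6S,8S,10R,12R)-10-methoxy-8-methyl-6-(prop-2-en-1-yl)-12-propyl-1,5-dioxacyclododec-3-en-2-one | CCC[C@@H]1C[C@H](OC)C[C@H](C)C[C@H](CC=C)O/C=C/C(=O)O1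
F6 | step 9 | (4R,6R,8R)-10-{[tert-butyl(dimethyl)silyl]oxy}-6-hydroxy-8-methyldecan-4-yl acetate | CCC[C@@H](OC(C)=O)C[C@H](O)C[C@H](C)CCO[Si](C)(C)C(C)(C)C
F7 | step 9 | (4R,6R,8R)-10-{[tert-butyl(dimethyl)silyl]oxy}-6-methoxy-8-methyldecan-4-yl acetate | CCC[C@@H](OC(C)=O)C[C@H](OC)C[C@H](C)CCO[Si](C)(C)C(C)(C)C
F8 | step 9 | (4R,6R,8R)-10-{[tert-butyl(dimethyl)silyl]oxy}-6-methoxy-8-methyldecan-4-ol | CCC[C@@H](O)C[C@H](OC)C[C@H](C)CCO[Si](C)(C)C(C)(C)C
F9 | step 9 | 3,3-dimethoxypropanoic acid | COC(OC)CC(=O)O
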